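**Retrosynthetic overview**

1. The target, (5'S)-4,5'-retro-β,β-carotene, is traced back by reductive 1,4-elimination to an E-ene-1,4-diol and then by trans-reduction to a but-2-yne-1,4-diol. The feature used is the diene C6'=C7'–C8'=C9' beside ring B: C6' (the ring B carbon between C1' and C5') and the methyl-bearing C9' carry no hydrogen, while C7' and C8' are CH. This is the imprint of two carbonyl carbons bridged by the two carbons of acetylene.
2. The ynediol is cut at C6'–C7' and C8'–C9' into (S)-2,2,6-trimethylcyclohexanone, acetylene and the ring A C29 methyl ketone, joined in one pot by two successive carbonyl additions.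
3. The S ketone, which carries the only stereocentre (C5'), comes from enantioselective protonation of the silyl enol ether of the racemic ketone.
4. The C29 ketone comes from a Heck coupling (C15–C15') of anhydroretinol, made by dehydrating retinol and already carrying the retro ring A, with a C9 iodotrienone built from (E)-3-methylpent-2-en-4-yn-1-ol.
5. No ring is formed in the route: ring A is taken from retinol and ring B from the trimethylcyclohexanone.

Key step: step 9

Assumption: (S)-BINOL·SnCl4 is taken to protonate the enol ether on the face that gives the S ketone, by transfer of the facial preference known for 2-substituted cyclohexanone silyl enol ethers; if the sense proves opposite, (R)-BINOL is used instead.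
Remark: steps 7 to 11 are run under argon, in dim light, in base-washed glassware, and polyene intermediates are carried forward without storage.

**Route**

Step 1
Reactants: 1 2,2,6-trimethylcyclohexanone (racemic)
Product: 3 trimethyl[(2,6,6-trimethylcyclohex-1-en-1-yl)oxy]silane, via lithium 2,6,6-trimethylcyclohex-1-en-1-olate 2 (not isolated)
Conditions: LiN(iPr)2, THF, −78 → 0 °C; Me3SiCl, −78 °C → rt
Reagents that add atoms: chlorotrimethylsilane, C[Si](C)(C)Cl
Why: Only C6 carries an α-hydrogen, so deprotonation gives a single enolate, which is trapped on oxygen (silyl enol ether formation).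

Step 2
Reactants: 3 trimethyl[(2,6,6-trimethylcyclohex-1-en-1-yl)oxy]silane
Product: 4 (S)-2,2,6-trimethylcyclohexanone
Conditions: (S)-BINOL (1.1 equiv), SnCl4 (1.0 equiv), toluene, −78 °C; aq NaHCO3; BINOL recovered
Reagents that add atoms: none
Why: Enantioselective protonation of a silyl enol ether by a Lewis-acid-assisted chiral Brønsted acid: the tin-bound binaphthol delivers its acidified hydroxyl proton to one face of C6 with loss of the silyl group, which should set C6 (the future C5') as S, and the low temperature and neutral work-up keep the hindered ketone from re-enolising; the enantiomeric purity is assayed by chiral GC before use.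

Step 3
Reactants: 5 (E)-3-methylpent-2-en-4-yn-1-ol
Product: 6 (2E,4E)-3-methyl-5-(tributylstannyl)penta-2,4-dien-1-ol
Conditions: nBu3SnH, PdCl2(PPh3)2 (2 mol%), THF, 0 °C → rt
Reagents that add atoms: tributyltin hydride, CCCC[SnH](CCCC)CCCC
Why: Palladium-catalysed syn-hydrostannylation of the terminal alkyne places tin on the terminal carbon and gives the E vinylstannane, leaving the trisubstituted alkene and the free alcohol untouched.

Step 4
Reactants: 6 (2E,4E)-3-methyl-5-(tributylstannyl)penta-2,4-dien-1-ol
Product: 7 (2E,4E)-5-iodo-3-methylpenta-2,4-dien-1-ol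
Conditions: I2, CH2Cl2, 0 °C; aq Na2S2O3, KF
Reagents that add atoms: iodine, II
Why: Iododestannylation of a vinylstannane proceeds with retention of the E geometry.

Step 5
Reactants: 7 (2E,4E)-5-iodo-3-methylpenta-2,4-dien-1-ol
Product: 8 (2E,4E)-5-iodo-3-methylpenta-2,4-dienal
Conditions: MnO2 (activated, excess), CH2Cl2, rt, dark
Reagents that add atoms: none
Why: Activated MnO2 oxidises the allylic alcohol selectively to the enal without touching the vinyl iodide or the alkene geometry.

Step 6
Reactants: 8 (2E,4E)-5-iodo-3-methylpenta-2,4-dienal
Product: 9 (3E,5E,7E)-8-iodo-6-methylocta-3,5,7-trien-2-one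
Conditions: Ph3P=CHC(O)CH3, toluene, 60 °C, dark
Reagents that add atoms: 1-(triphenyl-λ5-phosphanylidene)propan-2-one, CC(=O)C=P(c1ccccc1)(c1ccccc1)c1ccccc1
Why: Wittig olefination with a ketone-stabilised ylide gives the E enone and adds the three carbons C10', C9' and the C9' methyl.

Step 7
Reactants: 10 all-trans-retinol
Product: 11 anhydroretinol, (6E)-6-[(2E,4E,6E)-3,7-dimethylnona-2,4,6,8-tetraen-1-ylidene]-1,5,5-trimethylcyclohex-1-ene
Conditions: TsOH·H2O (cat.), toluene, rt, Ar, dark; aq NaHCO3; used at once
Reagents that add atoms: none
Why: Acid-catalysed dehydration of retinol: ionisation of the allylic C15 hydroxyl gives the delocalised retinyl cation, which loses a proton from C4 to give the fully conjugated retro hexaene with the ring A diene C4=C5/C6=C7 and a terminal C14=C15 vinyl group.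

Step 8
Reactants: 11 anhydroretinol (1.3 equiv); 9 (3E,5E,7E)-8-iodo-6-methylocta-3,5,7-trien-2-one
Product: 12 ring A C29 methyl ketone, (3E,5E,7E,9E,11E,13E,15E)-6,11,15-trimethyl-17-[(1E)-2,6,6-trimethylcyclohex-2-en-1-ylidene]heptadeca-3,5,7,9,11,13,15-heptaen-2-one
Conditions: Pd(OAc)2 (5 mol%), nBu4NCl, K2CO3, DMF, rt, Ar, dark
Reagents that add atoms: none
Why: Mizoroki–Heck vinylation of the terminal CH2 of a 1,3-diene under ligand-free phase-transfer conditions: zerovalent palladium formed from Pd(OAc)2 inserts into the C–I bond of 9, the vinylpalladium adds syn across the only monosubstituted alkene of 11 with carbon going to the unhindered C15, and syn β-hydride elimination gives the E C14=C15 bond, the E geometry of the iodide being kept at C15'=C14'.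

Step 9
Reactants: 13 acetylene; 4 (S)-2,2,6-trimethylcyclohexanone; 12 ring A C29 methyl ketone
Product: 17 C40 but-2-yne-1,4-diol, (6S)-1-[(4E,6E,8E,10E,12E,14E,16E)-3-hydroxy-3,7,12,16-tetramethyl-18-[(1E)-2,6,6-trimethylcyclohex-2-en-1-ylidene]octadeca-4,6,8,10,12,14,16-heptaen-1-yn-1-yl]-2,2,6-trimethylcyclohexan-1-ol (5'S; both configurations at C6' and at C9'), via lithium acetylide 14 (not isolated), via dichlorocerium acetylide 15 (not isolated), via (6S)-1-ethynyl-2,2,6-trimethylcyclohexan-1-ol 16 (not isolated)
Conditions: 13 (excess), nBuLi (1.0 equiv), THF, −78 °C; CeCl3 (anhydrous, 1.1 equiv); 4 (1.05 equiv), −78 → 0 °C; Ar purge of residual C2H2; nBuLi (1.0 equiv), CeCl3 (1.1 equiv), −78 °C; 12 (0.8 equiv), −78 → −30 °C, dark; aq NH4Cl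
Reagents that add atoms: none
Why: Monolithium acetylide 14 is transmetallated with CeCl3 to the weakly basic, oxophilic cerium acetylide 15, which adds 1,2 to the C6' carbonyl of 4 (bond C6'–C7') to give 16 as its metal alkoxide; a second equivalent of nBuLi then removes the acetylenic proton and the resulting O,C-dimetalated alkynide, again on cerium, adds 1,2 to the C9' carbonyl of 12 (bond C8'–C9'). The closest known reaction type is the stepwise ethynylation of two different ketones through a propargylic alkoxide–alkynide to give an unsymmetrical but-2-yne-1,4-diol, combined with organocerium 1,2-addition to enolisable ketones. No ring is closed. The two new carbinol centres C6' and C9' form without control and are both removed in step 11, so their configuration does not matter, while C5' is a spectator that ends next to an sp3 carbinol carbon, where it is neither allylic nor acidic. The step needs carbonyl addition in preference to conjugate addition along the heptaenone and freedom from enolisation at C5' of 4 and at the methyl group of 12; the small, linear, hard acetylide attacks the carbonyl carbon even between the quaternary C1' and the tertiary C5', cerium lowers the basicity of the nucleophile, and the temperature stays at or below −30 °C in the second stage. Free acetylide is kept out of the second stage by using 4 in slight excess over nBuLi in the first stage and by purging residual acetylene before the second metalation, so that 12 meets only the alkynide derived from 16.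

Step 10
Reactants: 17 C40 but-2-yne-1,4-diol
Product: 18 C40 (E)-but-2-ene-1,4-diol, (6S)-1-[(1E,4E,6E,8E,10E,12E,14E,16E)-3-hydroxy-3,7,12,16-tetramethyl-18-[(1E)-2,6,6-trimethylcyclohex-2-en-1-ylidene]octadeca-1,4,6,8,10,12,14,16-octaen-1-yl]-2,2,6-trimethylcyclohexan-1-ol (5'S; both configurations at C6' and at C9')
Conditions: NaAlH2(OCH2CH2OCH3)2 (4 equiv), THF, 0 °C → rt, dark; aq KNaC4H4O6 (potassium sodium tartrate)
Reagents that add atoms: none
Why: Alkoxide-directed trans-hydroalumination of a propargylic alcohol: each flanking aluminium alkoxide delivers hydride to the alkyne and protonolysis of the vinylalanate gives the E C7'=C8' alkene, while the polyene, which has no such directing oxygen on an alkyne, is left alone at this temperature.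

Step 11
Reactants: 18 C40 (E)-but-2-ene-1,4-diol
Product: 19 (5'S)-4,5'-retro-β,β-carotene (all-E, including 6E and 6'E), the target
Conditions: TiCl3, LiAlH4 (2:1), THF, 0 °C → reflux, then rt; Et3N; 18, rt, dark; aq K2CO3, base-washed alumina
Reagents that add atoms: none
Why: Low-valent-titanium reductive 1,4-elimination of a 2-ene-1,4-diol to a 1,3-diene: both hydroxyls are bound as titanium alkoxides and both C–O bonds are cleaved reductively through an allylic, here polyenylic, radical, which moves the double bond from C7'=C8' to C6'=C7' and C8'=C9'; the geometry is settled thermodynamically at the delocalised intermediate, E at C8'=C9' for the extended chain and E at C6'=C7' because C8' turns toward the C5' methine and away from the quaternary C1', and C5', never deprotonated or ionised under these aprotic, amine-buffered conditions, should stay S.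

**Compound list**

1 | 2,2,6-trimethylcyclohexanone (racemic) | CC1CCCC(C)(C)C1=O | starting material
2 | lithium 2,6,6-trimethylcyclohex-1-en-1-olate | CC1=C(O[Li])C(C)(C)CCC1 | intermediate (not isolated)
3 | trimethyl[(2,6,6-trimethylcyclohex-1-en-1-yl)oxy]silane | CC1=C(O[Si](C)(C)C)C(C)(C)CCC1 | intermediate
4 | (S)-2,2,6-trimethylcyclohexanone | O=C1[C@@H](C)CCCC1(C)C | intermediate
5 | (E)-3-methylpent-2-en-4-yn-1-ol | C#C/C(C)=C/CO | starting material
6 | (2E,4E)-3-methyl-5-(tributylstannyl)penta-2,4-dien-1-ol | CCCC[Sn](CCCC)(CCCC)/C=C/C(C)=C/CO | intermediate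
7 | (2E,4E)-5-iodo-3-methylpenta-2,4-dien-1-ol | I/C=C/C(C)=C/CO | intermediate
8 | (2E,4E)-5-iodo-3-methylpenta-2,4-dienal | I/C=C/C(C)=C/C=O | intermediate
9 | (3E,5E,7E)-8-iodo-6-methylocta-3,5,7-trien-2-one | I/C=C/C(C)=C/C=C/C(C)=O | intermediate
10 | all-trans-retinol | CC1=C(/C=C/C(C)=C/C=C/C(C)=C/CO)C(C)(C)CCC1 | starting material
11 | anhydroretinol, (6E)-6-[(2E,4E,6E)-3,7-dimethylnona-2,4,6,8-tetraen-1-ylidene]-1,5,5-trimethylcyclohex-1-ene | CC1=CCCC(C)(C)\C1=C/C=C(C)/C=C/C=C(C)/C=C | intermediate
12 | ring A C29 methyl ketone, (3E,5E,7E,9E,11E,13E,15E)-6,11,15-trimethyl-17-[(1E)-2,6,6-trimethylcyclohex-2-en-1-ylidene]heptadeca-3,5,7,9,11,13,15-heptaen-2-one | CC1=CCCC(C)(C)\C1=C/C=C(C)/C=C/C=C(C)/C=C/C=C/C(C)=C/C=C/C(C)=O | intermediate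
13 | acetylene | C#C | starting material
14 | lithium acetylide | [Li]C#C | intermediate (not isolated)
15 | dichlorocerium acetylide | C#C[Ce](Cl)Cl | intermediate (not isolated)
16 | (6S)-1-ethynyl-2,2,6-trimethylcyclohexan-1-ol, both C1 epimers, formed as its metal alkoxide | C#CC1(O)[C@@H](C)CCCC1(C)C | intermediate (not isolated)
17 | C40 but-2-yne-1,4-diol, 5'S, C6' and C9' as mixtures | CC1=CCCC(C)(C)\C1=C/C=C(C)/C=C/C=C(C)/C=C/C=C/C(C)=C/C=C/C(C)(O)C#CC1(O)[C@@H](C)CCCC1(C)C | intermediate
18 | C40 (E)-but-2-ene-1,4-diol, 5'S, C6' and C9' as mixtures | CC1=CCCC(C)(C)\C1=C/C=C(C)/C=C/C=C(C)/C=C/C=C/C(C)=C/C=C/C(C)(O)/C=C/C1(O)[C@@H](C)CCCC1(C)C | intermediate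
19 | (5'S)-4,5'-retro-β,β-carotene, all-E | CC1=CCCC(C)(C)\C1=C/C=C(C)/C=C/C=C(C)/C=C/C=C/C(C)=C/C=C/C(C)=C/C=C1\[C@@H](C)CCCC1(C)C | target

**Step count**

Total: 11 steps. Longest linear sequence: 8 steps (steps 3, 4, 5, 6, 8, 9, 10, 11, from 5).

**Steps most likely to fail**

Step 9. The second addition may stall because the O,C-dimetalated alkynide aggregates and reacts sluggishly. The methyl ketone of 12 may be enolised instead of attacked. Any acetylide left from the first stage would ethynylate 12.
Fallback, from 4 and 13, back at 17: the first addition is run alone and worked up, so that (6S)-1-ethynyl-2,2,6-trimethylcyclohexan-1-ol 16 is isolated and purified. Its tertiary hydroxyl is silylated with Me3SiOTf and 2,6-lutidine to give [(6S)-1-ethynyl-2,2,6-trimethylcyclohexyl]oxy(trimethyl)silane F3. F3 is lithiated with one equivalent of nBuLi, treated with CeCl3 and added to 12 at −78 °C as a soluble mono-anion, which gives the mono-silylated ynediol F4. Fluoride (nBu4NF, THF, 0 °C) then frees the ring B hydroxyl and returns 17.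

Step 8. The polyene 11 may oxidise or oligomerise faster than it inserts. Insertion may occur at an internal alkene. The allylpalladium formed after insertion may be trapped or may isomerise the chain instead of undergoing β-hydride elimination.
Fallback, from 10 and 9, back at 12: retinol 10 is oxidised with MnO2 to all-trans-retinal F1. F1 and iodide 9 are joined by a Nozaki–Hiyama–Kishi reaction (CrCl2, NiCl2 cat., DMSO/THF, rt), in which the vinylchromium adds to the aldehyde and ignores the methyl ketone; this gives the C15 carbinol, the C29 hydroxy ketone F2. F2 is dehydrated with catalytic TsOH in toluene, the C15 cation losing a proton from C4 as in the conversion of retinol into anhydroretinol. This gives 12 with the retro ring A generated after the C15–C15' bond instead of before it.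

Step 11. Lewis-acidic titanium and aluminium chlorides may protonate or ionise the finished polyene and let the double bonds slide into ring B, which would erase C5'. The new C6'=C7' and C8'=C9' bonds may form as E/Z mixtures. The allyltitanium intermediate may be protonated, giving partial reduction instead of elimination.
Fallback, from 17, back at 19: the ynediol 17 is heated with excess LiAlH4 in THF (Whiting diene synthesis). Hydroalumination of the alkyne, loss of one aluminium alkoxide to an allenic carbinol and an SN2' hydride delivery with loss of the second oxygen give the diene directly under basic, chloride-free conditions; no new compound is made (F0) and 18 is bypassed.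

**Further compounds**

F1 | step 8 | all-trans-retinal | CC1=C(/C=C/C(C)=C/C=C/C(C)=C/C=O)C(C)(C)CCC1
F2 | step 8 | C29 hydroxy ketone, (3E,5E,7E,10E,12E,14E,16E)-9-hydroxy-6,11,15-trimethyl-17-(2,6,6-trimethylcyclohex-1-en-1-yl)heptadeca-3,5,7,10,12,14,16-heptaen-2-one (racemic at the carbinol) | CC1=C(/C=C/C(C)=C/C=C/C(C)=C/C(O)/C=C/C(C)=C/C=C/C(C)=O)C(C)(C)CCC1
F3 | step 9 | [(6S)-1-ethynyl-2,2,6-trimethylcyclohexyl]oxy(trimethyl)silane | C#CC1(O[Si](C)(C)C)[C@@H](C)CCCC1(C)C
F4 | step 9 | C40 but-2-yne-1,4-diol with the ring B (C6') hydroxyl as trimethylsilyl ether | CC1=CCCC(C)(C)\C1=C/C=C(C)/C=C/C=C(C)/C=C/C=C/C(C)=C/C=C/C(C)(O)C#CC1(O[Si](C)(C)C)[C@@H](C)CCCC1(C)C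
F0 | step 11 | none | none
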